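I am the chemist following this flask, with its early readings and the earlier run at half the substrate in hand.

all flasks: gas phase 13 mM (held); free catalyst 0.30 mM; added ligand 0.37 mM; impurity 0.31 mM
- eta: substrate 0.050 M; the very flask that is asked about, followed so far
- theta: substrate 0.025 M; run made earlier
- flask: substrate 0.050 M; time 6.0 min

eta run (percent of the substrate charged)

| time / s | target / % | substrate / % |
|---|---|---|
| 10.0 | 0 | 99.6 |
| 12.0 | 0 | 100.1 |
| 20.0 | 0.4 | 99.4 |
| 30.0 | 0.3 | 99.1 |
| 50.0 | 1.6 | 99.3 |
| 80.0 | 2.3 | 97.2 |

theta run (percent of the substrate charged)

| time / min | target / % | substrate / % |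
|---|---|---|
| 0.333 | 0.6 | 99.8 |
| 0.500 | 0.3 | 99.4 |
| 0.833 | 1.6 | 98.2 |
| 1.33 | 2.7 | 96.9 |
| 2.00 | 4.3 | 95.3 |
| 3.00 | 6.0 | 94.3 |
| 4.00 | 7.4 | 92.8 |

(each reading ± 0.3 percentage points)

- the target standing at 6.0 min, as a percentage of the substrate charged
- concentration of dissolved gas in solution at 3.0 min, in percent of saturation
- the change that raises the amount of target at 6.0 min, in percent of the substrate charged most ("none" if none brings more than 2 percentage points) (grey / violet / amber / none)
- amount of target at 6.0 min, in percent of the substrate charged, after violet

- at the start none of the gas phase is in solution

- grey: doubling the amount of free catalyst, all else as stated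
- violet: doubling the saturation concentration of gas phase, all else as stated
- amber: doubling the transfer coefficient of the gas phase, all else as stated

Near 80.0 s the flask's target reads 2.3% and the theta run reads 2.7% at 1.33 min, which agree within the scatter of their difference. I therefore read the reaction as first order in substrate and carry the theta percent curve over to this flask.

From 0.833 min to 2.00 min the theta target grows at 0.0231 min⁻¹ as a fraction of the charge, and from there to 4.00 min at 0.0155 min⁻¹. Dividing the time between the midpoints by the logarithm of that ratio gives 3.95 min. I call this reading the life of the rate, the time in which the rate falls by a factor of e.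

The bracket comes next. I take it that target is not lost, so the last theta reading, 7.4%, is my floor for this flask. If the last rate simply held, the target at 6.0 min would be 10.5%. If the rate keeps falling with this life, the top tightens to 9.29%, and I commit to that range.

The forecast gives 9.5%, 96% of saturation, grey as best and 15% after violet, on the ground that the falling rate “suggests the catalyst is dying”, so its target lies inside the wide bracket but above my tightened top.

The flask gives 7.94%, inside my range, with dissolved gas at 69.1% of saturation at 3.0 min. The best change is grey, gaining 9.3 percentage points, and violet reaches 15.3%.

    gas phase ⇌ dissolved gas, rate k1*(csat - [dissolved gas]) (kL = 0.00880 s⁻¹)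
    substrate + dissolved gas + free catalyst → free catalyst + target (k = 2200 M⁻² s⁻¹)
    free catalyst → spent catalyst A (k = 0.0140 s⁻¹)
    free catalyst + added ligand ⇌ idle complex, settled at all times (K = 8000 M⁻¹)
    free catalyst + impurity → spent catalyst B (k = 110 M⁻¹ s⁻¹)

In this flask free catalyst falls from 3.88% to 0.940% between 3.0 min and 6.0 min, a life of 2.11 min, shorter than my reading, while dissolved gas climbs from 0.00898 M to 0.0117 M. The neighbouring flask holds 7.7 × 10⁻⁴ M of impurity against 0.31 mM in this flask, with all else the same. If life goes inversely with impurity, mine shrinks to 1.59 min, and target scaled with it becomes 3.20%, a drop of 0.395 in powers of ten. The target of the neighbouring flask stands lower than that scaled figure, at 2.43%, a drop of 0.514, with 83.3% of the catalyst charged as spent catalyst B.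

(The data stem from a simulated flask for substances that don't exist; noise was put on by code.)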